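Assumption: lupalbigenin has no stereocentre, and both prenyl alkenes end in gem-dimethyl groups, so there is no E/Z isomerism. The molecule is achiral, and "single enantiomer" is taken to mean the one structure drawn.

## Retrosynthetic overview
1. Lupalbigenin comes from its 5,7-bis-MOM ether by mild acid in the last step.
2. Ring C is closed last, in the same operation that makes C3–C1′. An aryl radical from unprotected 4-iodo-2-prenylphenol adds to Cα of an o-hydroxyaryl enaminone. The resulting α-amino radical becomes an iminium, the phenol captures it (O1–C2), and Me2NH leaves. No 3-halochromone, B-ring organometallic or deoxybenzoin is needed.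
3. The enaminone comes from a methyl ketone, which comes from symmetric 3,5-bis(MOMO)-4-prenylphenol. Its two ortho sites are identical, so the prenyl group can only end at C6 and never at C8.
4. That phenol comes from resorcinol by MOM protection, lithiation/prenylation at C2, and sterically governed C–H borylation/oxidation at C5, which supplies the third oxygen.
5. Rings A and B come from resorcinol and 4-iodophenol. Only ring C is constructed.

## Route

**Step 1**
Reactants: 1 resorcinol
Product: 2 1,3-bis(methoxymethoxy)benzene
Conditions: MOMCl (2.5 equiv), i-Pr2NEt, CH2Cl2, 0 °C → rt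
Reagents that add atoms: chloromethyl methyl ether, COCCl
Why: Standard O-alkylation (MOM protection) gives a base-stable group that is also a strong director for ortho-metalation.

**Step 2**
Reactants: 2; 3 prenyl bromide (1-bromo-3-methylbut-2-ene)
Product: 4 1,3-bis(methoxymethoxy)-2-(3-methylbut-2-en-1-yl)benzene
Conditions: n-BuLi (1.1 equiv), THF, 0 °C → rt, 1 h; then 3, −78 °C → rt
Reagents that add atoms: prenyl bromide 3, CC(C)=CCBr
Why: Directed ortho-metalation occurs only at C2 between the two cooperating OMOM groups, and the aryllithium displaces the primary allylic bromide (SN2).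

**Step 3**
Reactants: 4
Product: 5 3,5-bis(methoxymethoxy)-4-(3-methylbut-2-en-1-yl)phenol
Conditions: [Ir(OMe)(cod)]2 (1.5 mol %), dtbpy (3 mol %), B2pin2, THF, 60 °C; then 30 % H2O2, aq NaOH, 0 °C (one pot)
Reagents that add atoms: hydrogen peroxide, OO (phenolic O); B2pin2 leaves no atoms in the product
Why: Sterically controlled Hartwig–Miyaura C–H borylation can reach only C5–H (the other ring C–H bonds are ortho to OMOM), and basic peroxide oxidises ArBpin to ArOH without touching an unactivated trisubstituted alkene.

**Step 4**
Reactants: 5; 6 N-methoxy-N-methylacetamide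
Product: 7 1-[6-hydroxy-2,4-bis(methoxymethoxy)-3-(3-methylbut-2-en-1-yl)phenyl]ethan-1-one
Conditions: n-BuLi (2.2 equiv), TMEDA, THF, −78 → 0 °C, 1 h; then 6, −78 °C → rt; aq NH4Cl
Reagents that add atoms: Weinreb amide 6, CC(=O)N(C)OC
Why: After O-deprotonation, cooperative OLi/OMOM directed ortho-metalation lithiates the C–H flanked by both oxygens (the two such sites are equivalent), and Weinreb acylation stops at the ketone; keeping the mixture at or below 0 °C limits allylic/benzylic deprotonation of the prenyl CH2.

**Step 5**
Reactants: 7; 8 N,N-dimethylformamide dimethyl acetal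
Product: 9 (E)-3-(dimethylamino)-1-[6-hydroxy-2,4-bis(methoxymethoxy)-3-(3-methylbut-2-en-1-yl)phenyl]prop-2-en-1-one
Conditions: 8 (3 equiv), toluene, 95 °C, 3 h
Reagents that add atoms: DMF-DMA 8, COC(OC)N(C)C
Why: Enaminone condensation of a 2-hydroxy-4,6-dialkoxyacetophenone is routine, the chelated OH is not methylated, and the E-alkene is the thermodynamic product.

**Step 6**
Reactants: 10 4-iodophenol; 3 prenyl bromide
Product: 11 4-iodo-2-(3-methylbut-2-en-1-yl)phenol
Conditions: NaH (1.05 equiv), toluene, 0 °C → rt; then 3, rt, 18 h
Reagents that add atoms: prenyl bromide 3, CC(C)=CCBr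
Why: A tight sodium phenoxide ion pair in a non-polar solvent favours ortho C-allylation over O-alkylation, the para position is blocked by iodine, and a moderate yield is acceptable for a one-step fragment.

**Step 7 (key step)**
Reactants: 9; 11 (2 equiv)
Product: 12 3-[4-hydroxy-3-(3-methylbut-2-en-1-yl)phenyl]-5,7-bis(methoxymethoxy)-6-(3-methylbut-2-en-1-yl)-4H-chromen-4-one
Conditions: fac-Ir(ppy)3 (2 mol %), degassed MeCN/DMSO (0.3 M in 9), 450 nm LEDs, 25 °C, no added base
Reagents that add atoms: none (only 9 and 11; by-product Me2NH·HI)
Why: Proposed new method: excited fac-Ir(ppy)3 cleaves the C–I bond of 11 to a σ-aryl radical that adds to the nucleophilic Cα of the push–pull enaminone (the radical site is meta to its own prenyl group, so it cannot cyclise, and 0.3 M enaminone should outrun HAT or addition at the hindered trisubstituted alkenes), the α-amino radical then becomes an iminium either by Ir(IV) oxidation or by iodine-atom abstraction from a second molecule of 11 (an XAT chain), and the ortho-OH closes O1–C2 with loss of Me2NH·HI, making the process redox-neutral; the closest known reaction types are the visible-light Meerwein-type arylation/annulation of o-hydroxyaryl enaminones with arenediazonium salts and α-aminoalkyl-radical halogen-atom transfer from aryl iodides.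

**Step 8**
Reactants: 12
Product: 13 lupalbigenin
Conditions: 3 M aq HCl, MeOH, 50 °C, 2 h
Reagents that add atoms: none
Why: Acid-catalysed acetal hydrolysis removes both MOM groups, and dilute acid at or below 50 °C is the usual window in which ortho-prenyl phenols do not close to chromans; no stereocentre has to be set.

## Compound list
| No. | Name | SMILES | Role |
|---|---|---|---|
| 1 | resorcinol | Oc1cccc(O)c1 | starting material |
| 2 | 1,3-bis(methoxymethoxy)benzene | COCOc1cccc(OCOC)c1 | intermediate |
| 3 | prenyl bromide | CC(C)=CCBr | starting material |
| 4 | 1,3-bis(MOMO)-2-prenylbenzene | COCOc1cccc(OCOC)c1CC=C(C)C | intermediate |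
| 5 | 3,5-bis(MOMO)-4-prenylphenol | COCOc1cc(O)cc(OCOC)c1CC=C(C)C | intermediate |
| 6 | N-methoxy-N-methylacetamide | CC(=O)N(C)OC | starting material |
| 7 | 6-hydroxy-2,4-bis(MOMO)-3-prenylacetophenone | CC(=O)c1c(O)cc(OCOC)c(CC=C(C)C)c1OCOC | intermediate |
| 8 | DMF dimethyl acetal | COC(OC)N(C)C | starting material |
| 9 | (E)-enaminone of 7 | CN(C)/C=C/C(=O)c1c(O)cc(OCOC)c(CC=C(C)C)c1OCOC | intermediate |
| 10 | 4-iodophenol | Oc1ccc(I)cc1 | starting material |
| 11 | 4-iodo-2-prenylphenol | CC(C)=CCc1cc(I)ccc1O | intermediate |
| 12 | 5,7-di-O-MOM-lupalbigenin | CC(C)=CCc1cc(-c2coc3cc(OCOC)c(CC=C(C)C)c(OCOC)c3c2=O)ccc1O | intermediate |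
| 13 | lupalbigenin | CC(C)=CCc1cc(-c2coc3cc(O)c(CC=C(C)C)c(O)c3c2=O)ccc1O | target |

## Step count
- Total steps: 8
- Longest linear sequence: 7 (steps 1–5, 7 and 8)

## Steps most likely to fail
1. **Step 7.**
   - Risks: the electron-rich iodide may be reduced slowly, the aryl radical may abstract hydrogen from or add to the prenyl groups, and 9 may cyclise early to the 3-H chromone.
   - Fallback: make the same bond one stage earlier by a photostimulated SRN1 reaction. The dianion of ketone 7 (KOt-Bu, DMSO, hν) is coupled with the MOM ether of 11, where the enolate traps the aryl radical at close to the diffusion limit. DMF-DMA then closes ring C on the resulting deoxybenzoin.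
2. **Step 4.**
   - Risks: the anionic ring may lithiate slowly, and deprotonation at the prenyl CH2 may compete.
   - Fallback: O-acetylate 5 and carry out a photo-Fries rearrangement (254 nm, hexane/MeOH). The acyl/phenoxyl radical pair can recombine only at the two equivalent ortho carbons, because the para position carries the prenyl group, and this gives 7 without any organolithium.
3. **Step 3.**
   - Risk: the Ir–boryl catalyst may hydroborate or isomerise the prenyl alkene.
   - Fallback: reverse the order. Borylate and oxidise 2 first to 3,5-bis(MOMO)phenol, then lithiate its lithium phenoxide between the two OMOM groups and add prenyl bromide to reach 5.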